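**Retrosynthetic overview**

1. Structural feature: two identical benzene rings joined by one CH2; in each ring (target numbering) C1 carries the CH2, C2, C3 and C6 carry Br, C4 and C5 carry OH. C2 and C6 are para and ortho to the C5–OH and both meta to C4, so a formyl group on C4 (a masked hydroxyl) and the C5–OH send bromine to the same two carbons, while C1 stays meta to the only free OH.
2. Last bonds: C3–Br and C3′–Br, by bromination of bis-catechol 11 at its only open position, ortho to the C4–OH.
3. Key disconnection: C4–O and C4′–O, by twofold Dakin oxidation of the tetrabromo bis-salicylaldehyde 9.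
4. 9 comes from bis-salicylaldehyde 8 by fourfold bromination; 8 comes from bisphenol 6 by magnesium-mediated double ortho-formylation.
5. 6 comes from 3-bromoanisole and 3-methoxybenzaldehyde (Grignard addition, ionic hydrogenation, O-demethylation). No ring is formed anywhere; both arenes are bought.

Key step: step 6

Remark: the target has no stereocentre and its conformers about the aryl–CH2 bonds interconvert, so it is treated as achiral and no stereocontrol is needed.
Remark: ring positions in the text follow the target numbering above; compound names use lowest locants, so the "3-hydroxy" group in the names of 8 and 9 is the C5–OH of the target and the formyl group sits on C4.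
Remark: reagents that only deliver atoms (paraformaldehyde, bromine, hydrogen peroxide) are given with SMILES on the reagent lines and carry no compound number.

**Route**

Step 1
Reactants: 1 3-bromoanisole; 2 3-methoxybenzaldehyde
Product: 4 bis(3-methoxyphenyl)methanol, via 3-methoxyphenylmagnesium bromide 3 (not isolated)
Conditions: Mg, I2 (cat.), THF, reflux; then 2, 0 °C → rt; 1 M HCl, 0 °C
Reagents that add atoms: none
Why: Grignard addition of an arylmagnesium bromide to a non-enolisable aryl aldehyde should give the diaryl carbinol cleanly, and the carbinol carbon bears two identical aryl groups, so no stereocentre arises.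

Step 2
Reactants: 4 bis(3-methoxyphenyl)methanol
Product: 5 bis(3-methoxyphenyl)methane
Conditions: Et3SiH (3 equiv), TFA, CH2Cl2, 0 °C → rt
Reagents that add atoms: none
Why: Ionic hydrogenation, in which TFA ionises the benzhydrol to the diarylmethyl cation and excess silane traps it by hydride transfer faster than Friedel–Crafts self-alkylation, with the aryl methyl ethers inert.

Step 3
Reactants: 5 bis(3-methoxyphenyl)methane
Product: 6 bis(3-hydroxyphenyl)methane
Conditions: BBr3 (3 equiv), CH2Cl2, −78 °C → rt; then H2O, 0 °C
Reagents that add atoms: none
Why: Boron tribromide cleavage of aryl methyl ethers (O–B complexation, then bromide attack at methyl) should free both phenols without touching the diarylmethane CH2.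

Step 4
Reactants: 6 bis(3-hydroxyphenyl)methane
Product: 8 bis(4-formyl-3-hydroxyphenyl)methane, via bis[3-hydroxy-4-(hydroxymethyl)phenyl]methane 7 (not isolated)
Conditions: MgCl2 (anhydrous, 4 equiv), Et3N (8 equiv), (CH2O)n (14 equiv), MeCN, reflux; then 1 M HCl
Reagents that add atoms: paraformaldehyde (as formaldehyde), C=O
Why: Casnati–Skattebøl ortho-formylation, in which each magnesium phenoxide delivers formaldehyde to an ortho carbon through a chelate and the magnesium salicyl alkoxide 7 is oxidised by a second formaldehyde (Oppenauer-type hydride transfer); as with other 3-alkylphenols the open ortho carbon C4 (para to the hinge) should react in preference to C6 between OH and the hinge, and the chelated salicylaldehyde resists a second formylation.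

Step 5
Reactants: 8 bis(4-formyl-3-hydroxyphenyl)methane
Product: 9 bis(2,6-dibromo-4-formyl-3-hydroxyphenyl)methane
Conditions: Br2 (4.2 equiv), AcOH, rt → 50 °C, dark
Reagents that add atoms: bromine, BrBr
Why: Electrophilic aromatic bromination as in salicylaldehyde → 3,5-dibromosalicylaldehyde; C2 and C6 are para and ortho to the C5–OH and meta to the C4 formyl group so both substituents agree, whereas C1 (meta to OH, para to CHO) and C3 (meta to OH, ortho to CHO) should stay untouched.

Step 6
Reactants: 9 bis(2,6-dibromo-4-formyl-3-hydroxyphenyl)methane
Product: 11 bis(2,6-dibromo-3,4-dihydroxyphenyl)methane, via bis(2,6-dibromo-4-formyloxy-3-hydroxyphenyl)methane 10 (not isolated)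
Conditions: 30% aq. H2O2 (2.4 equiv), NaOH (4.5 equiv), degassed THF/H2O, N2, 0 °C → rt; then 1 M HCl
Reagents that add atoms: hydrogen peroxide, OO
Why: In base each salicylaldehyde unit is a phenoxide; hydroperoxide anion adds to the formyl carbon to give a tetrahedral peroxy-hemiacetal, and ring carbon C4 then shifts from carbon to the near peroxide oxygen as the O–O bond breaks, giving aryl formate 10, which hydroxide cleaves to the catechol and formate. This is the Dakin oxidation, with the conversion of 3,5-dibromosalicylaldehyde into 3,5-dibromocatechol as closest precedent, run here once on each ring to make the C4–O and C4′–O bonds. No ring is closed and no stereocentre is created, so neither a mode of closure nor a stereocontrol element applies. The step needs aryl instead of hydride migration, which the ortho phenoxide (the C5–O⁻) should secure by feeding electron density to the migrating carbon despite the two bromines. It also needs the catechol to survive, which near-stoichiometric peroxide, low temperature, exclusion of air and prompt acidification should provide, while the aryl bromides sit on electron-rich phenoxide rings and should not be displaced. The position of the new oxygen is fixed because it replaces the formyl carbon on the same ring atom.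

Step 7
Reactants: 11 bis(2,6-dibromo-3,4-dihydroxyphenyl)methane
Product: 12 bis(2,3,6-tribromo-4,5-dihydroxyphenyl)methane (target)
Conditions: Br2 (2.1 equiv), AcOH, 15 °C → rt
Reagents that add atoms: bromine, BrBr
Why: Electrophilic bromination at the single remaining C–H (C3, ortho to the C4–OH), as in the bromination of bromocatechols to tetrabromocatechol in acetic acid; stoichiometric bromine at room temperature should limit o-quinone formation and ipso attack at C1, and a dithionite wash at work-up would return any quinone to the catechol.

**Compound list**

1 | 3-bromoanisole | COc1cccc(Br)c1 | starting material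
2 | 3-methoxybenzaldehyde | COc1cccc(C=O)c1 | starting material
3 | 3-methoxyphenylmagnesium bromide | COc1cccc([Mg]Br)c1 | intermediate (not isolated)
4 | bis(3-methoxyphenyl)methanol | COc1cccc(C(O)c2cccc(OC)c2)c1 | intermediate
5 | bis(3-methoxyphenyl)methane | COc1cccc(Cc2cccc(OC)c2)c1 | intermediate
6 | bis(3-hydroxyphenyl)methane | Oc1cccc(Cc2cccc(O)c2)c1 | intermediate
7 | bis[3-hydroxy-4-(hydroxymethyl)phenyl]methane (present as its magnesium salt) | OCc1ccc(Cc2ccc(CO)c(O)c2)cc1O | intermediate (not isolated)
8 | bis(4-formyl-3-hydroxyphenyl)methane | O=Cc1ccc(Cc2ccc(C=O)c(O)c2)cc1O | intermediate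
9 | bis(2,6-dibromo-4-formyl-3-hydroxyphenyl)methane | O=Cc1cc(Br)c(Cc2c(Br)cc(C=O)c(O)c2Br)c(Br)c1O | intermediate (key-step precursor)
10 | bis(2,6-dibromo-4-formyloxy-3-hydroxyphenyl)methane | O=COc1cc(Br)c(Cc2c(Br)cc(OC=O)c(O)c2Br)c(Br)c1O | intermediate (not isolated)
11 | bis(2,6-dibromo-3,4-dihydroxyphenyl)methane | Oc1cc(Br)c(Cc2c(Br)cc(O)c(O)c2Br)c(Br)c1O | intermediate (key-step product)
12 | bis(2,3,6-tribromo-4,5-dihydroxyphenyl)methane | Oc1c(O)c(Br)c(Cc2c(Br)c(O)c(O)c(Br)c2Br)c(Br)c1Br | target

**Summary**

Total step count: 7. Longest linear sequence: 7 steps (1 → 4 → 5 → 6 → 8 → 9 → 11 → 12).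

Steps most likely to fail:

Step 6 (key step). The emerging catecholate may be oxidised further by peroxide or air in base (quinone formation, ring cleavage), or the second formyl group may react incompletely. Fallback, setting out from 9: O-methylation (MeI, K2CO3, DMF) should give bis(2,6-dibromo-4-formyl-3-methoxyphenyl)methane F1. Baeyer–Villiger oxidation with mCPBA in CH2Cl2, where the ortho methoxy group favours aryl migration, should give bis(2,6-dibromo-4-formyloxy-3-methoxyphenyl)methane F2. Methanolysis (K2CO3, MeOH) should give bis(2,6-dibromo-4-hydroxy-3-methoxyphenyl)methane F3, so that no free catechol ever meets an oxidant. BBr3 in CH2Cl2 then removes the methyl ethers and the route is rejoined at 11.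

Step 7. Bromine may oxidise the catechol to the o-quinone, or attack ipso at C1 (para to the C4–OH) and cut the CH2 hinge. Fallback, setting out from 11: exhaustive O-methylation (MeI, K2CO3, DMF) should give bis(2,6-dibromo-3,4-dimethoxyphenyl)methane F4, which cannot form a quinone. Bromination ortho to the C4–OMe (Br2, AcOH, 60 °C, with catalytic Fe if needed) should give bis(2,3,6-tribromo-4,5-dimethoxyphenyl)methane F5. BBr3 in CH2Cl2 then frees the four hydroxyls and the route is rejoined at 12.

Step 5. Bromination may stall at the crowded carbon between the OH and the hinge (C6), leaving mixtures of lower bromides, and forcing it with excess bromine may cause bromodeformylation. Fallback, setting out from 8: NBS (2 equiv) in MeCN at 0 °C should brominate only para to each OH and give bis(2-bromo-4-formyl-5-hydroxyphenyl)methane F6. The remaining ortho carbons are then brominated with NBS and catalytic i-Pr2NH in CH2Cl2, an amine-mediated ortho-selective delivery of bromine to the phenol, and the route is rejoined at 9.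

**Further compounds**

F1 | step 6 | bis(2,6-dibromo-4-formyl-3-methoxyphenyl)methane | COc1c(C=O)cc(Br)c(Cc2c(Br)cc(C=O)c(OC)c2Br)c1Br
F2 | step 6 | bis(2,6-dibromo-4-formyloxy-3-methoxyphenyl)methane | COc1c(OC=O)cc(Br)c(Cc2c(Br)cc(OC=O)c(OC)c2Br)c1Br
F3 | step 6 | bis(2,6-dibromo-4-hydroxy-3-methoxyphenyl)methane | COc1c(O)cc(Br)c(Cc2c(Br)cc(O)c(OC)c2Br)c1Br
F4 | step 7 | bis(2,6-dibromo-3,4-dimethoxyphenyl)methane | COc1cc(Br)c(Cc2c(Br)cc(OC)c(OC)c2Br)c(Br)c1OC
F5 | step 7 | bis(2,3,6-tribromo-4,5-dimethoxyphenyl)methane | COc1c(OC)c(Br)c(Cc2c(Br)c(OC)c(OC)c(Br)c2Br)c(Br)c1Br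
F6 | step 5 | bis(2-bromo-4-formyl-5-hydroxyphenyl)methane | O=Cc1cc(Br)c(Cc2cc(O)c(C=O)cc2Br)cc1O
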